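**Retrosynthetic overview**

1. The angelate and the isopropenyl group are taken back to the secondary and the tertiary hydroxyl of a cis-1,3-diol (C3–OH and the CMe2–OH carbon on C2 of the 2,3-dihydrobenzofuran).
2. Feature used: across the C2–C3 bond of the dihydrofuran ring (O1, C2, C3, C3a, C7a) the C3 oxygen is cis to the exocyclic carbon on C2, and an oxygen on that carbon is three bonds from C3. A silicon atom held on that oxygen can therefore close only a five-membered ring (Si, O, CMe2, C2, C3) onto the cis C3–H.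
3. Key disconnection: C3–O to C3–Si to C3–H, by iridium-catalysed C–H silylation of the diethyl(hydrido)silyl ether 16 to the cis-fused oxasilolane 17, then Tamao–Fleming oxidation with retention.
4. C2 and the dihydrofuran ring come from Shi epoxidation of an ortho-prenyl phenol and 5-exo epoxide opening. The prenyl group comes from an aromatic Claisen rearrangement on a phenol made from gallacetophenone, whose acetyl group is carried as a dioxolane through the silane chemistry.
5. Ring order: benzene ring (from gallacetophenone), dihydrofuran ring (step 10), temporary oxasilolane ring (step 12, opened again in step 13).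

Key step: step 12

Remark: locants C2, C3, C3a and so on follow the 2,3-dihydro-1-benzofuran numbering of the target; gallacetophenone, 3-chloro-3-methylbut-1-yne, diethylsilane, angelic acid and the D-fructose-derived Shi ketone are taken to be commercial.

**Route**

Step 1
Reactants: 1 gallacetophenone (1-(2,3,4-trihydroxyphenyl)ethanone)
Product: 2 1-[4-(benzyloxy)-2,3-dihydroxyphenyl]ethanone
Conditions: BnBr (1.05 equiv), NaHCO3, DMF, 40 °C
Reagents that add atoms: benzyl bromide, BrCc1ccccc1
Why: Williamson etherification under weak-base control; the 4-OH para to the acetyl group is the most acidic hydroxyl and the only one ionised by hydrogencarbonate (the 2-OH is hydrogen-bonded to the carbonyl), so it should be benzylated selectively.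

Step 2
Reactants: 2 1-[4-(benzyloxy)-2,3-dihydroxyphenyl]ethanone
Product: 3 1-[4-(benzyloxy)-2,3-dimethoxyphenyl]ethanone
Conditions: MeI (excess), K2CO3, DMF, 50 °C
Reagents that add atoms: iodomethane, CI
Why: exhaustive Williamson methylation of the two remaining phenols, with excess reagent and warming for the chelated 2-OH.

Step 3
Reactants: 3 1-[4-(benzyloxy)-2,3-dimethoxyphenyl]ethanone
Product: 4 2-[4-(benzyloxy)-2,3-dimethoxyphenyl]-2-methyl-1,3-dioxolane
Conditions: HOCH2CH2OH, TsOH·H2O (cat.), toluene, reflux, Dean–Stark; Et3N quench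
Reagents that add atoms: ethylene glycol, OCCO
Why: acid-catalysed ketalisation with azeotropic removal of water, placed here because the molecule carries no acid-sensitive group yet and the dioxolane is needed later to keep the aryl ketone away from the hydrosilane.

Step 4
Reactants: 4 2-[4-(benzyloxy)-2,3-dimethoxyphenyl]-2-methyl-1,3-dioxolane
Product: 5 2,3-dimethoxy-4-(2-methyl-1,3-dioxolan-2-yl)phenol
Conditions: H2 (1 atm), Pd/C, solid NaHCO3, EtOAc, rt
Reagents that add atoms: none
Why: hydrogenolysis of the benzyl aryl ether under neutral conditions, which the ketal and the methyl ethers should survive.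

Step 5
Reactants: 5 2,3-dimethoxy-4-(2-methyl-1,3-dioxolan-2-yl)phenol; 6 3-chloro-3-methylbut-1-yne
Product: 7 2-{2,3-dimethoxy-4-[(2-methylbut-3-yn-2-yl)oxy]phenyl}-2-methyl-1,3-dioxolane
Conditions: 6 (1.3 equiv), DBU, CuCl2·2H2O (cat.), MeCN, 0 °C to rt
Reagents that add atoms: none
Why: copper-catalysed O-alkylation of a phenol with a tertiary propargylic chloride, which goes through a copper-bound propargyl/allenyl electrophile and is run under basic conditions harmless to the ketal.

Step 6
Reactants: 7 2-{2,3-dimethoxy-4-[(2-methylbut-3-yn-2-yl)oxy]phenyl}-2-methyl-1,3-dioxolane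
Product: 8 2-{2,3-dimethoxy-4-[(2-methylbut-3-en-2-yl)oxy]phenyl}-2-methyl-1,3-dioxolane
Conditions: H2 (1 atm), Pd/CaCO3/Pb(OAc)2 (Lindlar catalyst), quinoline, EtOAc, rt
Reagents that add atoms: none
Why: Lindlar semi-hydrogenation of the terminal alkyne to the alkene, which turns the ether into a Claisen substrate and closes off the thermal route of aryl propargyl ethers to chromenes.

Step 7
Reactants: 8 2-{2,3-dimethoxy-4-[(2-methylbut-3-en-2-yl)oxy]phenyl}-2-methyl-1,3-dioxolane
Product: 10 2,3-dimethoxy-4-(2-methyl-1,3-dioxolan-2-yl)-6-(3-methylbut-2-en-1-yl)phenol, via ortho-dienone 9 (not isolated)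
Conditions: DMF, 120 °C
Reagents that add atoms: none
Why: aromatic Claisen rearrangement; the [3,3] shift transposes the 1,1-dimethylallyl group into a prenyl group at the only free ortho position (the other carries OMe), and the dienone tautomerises to the phenol.

Step 8
Reactants: 10 2,3-dimethoxy-4-(2-methyl-1,3-dioxolan-2-yl)-6-(3-methylbut-2-en-1-yl)phenol
Product: 11 tert-butyl[2,3-dimethoxy-4-(2-methyl-1,3-dioxolan-2-yl)-6-(3-methylbut-2-en-1-yl)phenoxy]dimethylsilane
Conditions: TBSCl, imidazole, DMF, rt
Reagents that add atoms: tert-butyldimethylsilyl chloride, CC(C)(C)[Si](C)(C)Cl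
Why: silylation of the phenol, which shields the electron-rich phenoxide from the dioxirane oxidant of the next step and postpones epoxide opening to a separate, controlled step.

Step 9
Reactants: 11 tert-butyl[2,3-dimethoxy-4-(2-methyl-1,3-dioxolan-2-yl)-6-(3-methylbut-2-en-1-yl)phenoxy]dimethylsilane
Product: 12 tert-butyl(6-{[(2R)-3,3-dimethyloxiran-2-yl]methyl}-2,3-dimethoxy-4-(2-methyl-1,3-dioxolan-2-yl)phenoxy)dimethylsilane
Conditions: D-fructose-derived Shi ketone (1,2:4,5-di-O-isopropylidene-β-D-erythro-2,3-hexodiulo-2,6-pyranose, 30 mol%), Oxone (2KHSO5·KHSO4·K2SO4), K2CO3, Bu4NHSO4, MeCN–CH2(OMe)2–aq. Na2B4O7 buffer (pH ca. 10.5), 0 °C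
Reagents that add atoms: potassium peroxymonosulfate (active part of Oxone), [K+].[O-]S(=O)(=O)OO
Why: Shi asymmetric epoxidation; the chiral dioxirane transfers oxygen to the trisubstituted alkene through a spiro transition state, and this ketone enantiomer should give the (R)-epoxide, which fixes the carbon that becomes C2.

Step 10
Reactants: 12 tert-butyl(6-{[(2R)-3,3-dimethyloxiran-2-yl]methyl}-2,3-dimethoxy-4-(2-methyl-1,3-dioxolan-2-yl)phenoxy)dimethylsilane
Product: 14 2-[(2S)-6,7-dimethoxy-5-(2-methyl-1,3-dioxolan-2-yl)-2,3-dihydro-1-benzofuran-2-yl]propan-2-ol, via epoxy phenol 13 (not isolated)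
Conditions: Bu4NF, THF, 0 °C to rt
Reagents that add atoms: none
Why: fluoride desilylation followed by intramolecular epoxide opening; the phenoxide attacks the secondary epoxide carbon in a 5-exo-tet SN2 reaction (preferred under base over 6-endo attack at the tertiary carbon), so C2 is formed with inversion as (S) and the tertiary alcohol is released.

Step 11
Reactants: 14 2-[(2S)-6,7-dimethoxy-5-(2-methyl-1,3-dioxolan-2-yl)-2,3-dihydro-1-benzofuran-2-yl]propan-2-ol; 15 diethylsilane
Product: 16 diethyl({2-[(2S)-6,7-dimethoxy-5-(2-methyl-1,3-dioxolan-2-yl)-2,3-dihydro-1-benzofuran-2-yl]propan-2-yl}oxy)silane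
Conditions: 15 (1.5 equiv), [Ir(cod)OMe]2 (cat.), THF, rt to 50 °C; volatiles removed in vacuo, used crude
Reagents that add atoms: none
Why: iridium-catalysed dehydrogenative silylation of an alcohol with a dihydrosilane (H2 is lost); the bulk of the tertiary alkoxy group and the excess silane should stop it at the mono(alkoxy)hydrosilane, and the dioxolane keeps the acetyl group from being hydrosilylated.

Step 12
Reactants: 16 diethyl({2-[(2S)-6,7-dimethoxy-5-(2-methyl-1,3-dioxolan-2-yl)-2,3-dihydro-1-benzofuran-2-yl]propan-2-yl}oxy)silane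
Product: 17 cis-fused oxasilolane: the (2R,3R)-2,3-dihydro-1-benzofuran derived from 16 in which C3 is bonded to the SiEt2 group of the side-chain silyl ether (ring Si–O–CMe2–C2–C3), with 6,7-dimethoxy and 5-(2-methyl-1,3-dioxolan-2-yl) groups unchanged
Conditions: [Ir(cod)OMe]2 (2–4 mol%), 3,4,7,8-tetramethyl-1,10-phenanthroline (5–8 mol%), norbornene (1.5 equiv), THF, 100–120 °C, sealed tube
Reagents that add atoms: none
Why: The Si–H bond of 16 adds to the phenanthroline-ligated iridium centre and norbornene is hydrogenated to norbornane, which leaves an iridium silyl species tethered through Si–O–CMe2 to C2; this species cleaves the benzylic C3–H bond and reductive elimination forms the C3–Si bond. The closest known reaction type is the iridium-catalysed intramolecular silylation of secondary alkyl C–H bonds gamma to the oxygen of diethyl(hydrido)silyl ethers of tertiary alcohols, used here on a benzylic ring methylene. The ring closed is the five-membered 1,2-oxasilolane (Si, O, CMe2, C2, C3), which forms by C–Si reductive elimination from a six-membered iridacycle and is cis-fused to the dihydrofuran ring across C2–C3. The new stereocentre C3 is controlled by the C2 stereocentre, because the three-atom tether lets only the C3 hydrogen on the face of the CMe2O group reach the metal and a trans-fused bicyclo[3.3.0] framework is out of reach. The step needs regioselectivity and a choice between the two diastereotopic C3 hydrogens: C3 is the only carbon gamma to the silyl ether oxygen (the geminal methyl groups are beta and would give a four-membered ring, the aromatic C4–H would need a seven-membered ring), and the dioxolane removes the one group, the aryl ketone, that a hydrosilane and iridium would reduce.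

Step 13
Reactants: 17 cis-fused oxasilolane
Product: 18 (2S,3R)-2-(2-hydroxypropan-2-yl)-6,7-dimethoxy-5-(2-methyl-1,3-dioxolan-2-yl)-2,3-dihydro-1-benzofuran-3-ol
Conditions: 30% H2O2, KHCO3, KF, THF–MeOH, 50 °C; aq. Na2S2O3 work-up
Reagents that add atoms: hydrogen peroxide, OO
Why: Tamao–Fleming oxidation; peroxide adds to the fluoride-activated alkoxysilane and C3 migrates from silicon to oxygen with retention, so the C3–O bond appears on the face that carried silicon (cis to the side chain) and both hydroxyls are freed, while the roughly 120° angle between C3–Si and C2–O1 in the cis-fused bicycle should disfavour beta-elimination of the ring oxygen.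

Step 14
Reactants: 18 (2S,3R)-2-(2-hydroxypropan-2-yl)-6,7-dimethoxy-5-(2-methyl-1,3-dioxolan-2-yl)-2,3-dihydro-1-benzofuran-3-ol
Product: 19 1-[(2S,3R)-3-hydroxy-2-(2-hydroxypropan-2-yl)-6,7-dimethoxy-2,3-dihydro-1-benzofuran-5-yl]ethanone
Conditions: PPTS (cat.), THF–H2O, rt to 40 °C
Reagents that add atoms: water, O
Why: acid-catalysed ketal hydrolysis; the dioxolane on the alkoxy-substituted aryl carbon ionises far more readily than the benzylic C3–OH, so the acetyl group should be released with the diol intact, and its electron withdrawal then protects the benzylic C3–O bond in the last two steps.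

Step 15
Reactants: 19 1-[(2S,3R)-3-hydroxy-2-(2-hydroxypropan-2-yl)-6,7-dimethoxy-2,3-dihydro-1-benzofuran-5-yl]ethanone; 20 angelic acid ((2Z)-2-methylbut-2-enoic acid)
Product: 22 (2S,3R)-5-acetyl-2-(2-hydroxypropan-2-yl)-6,7-dimethoxy-2,3-dihydro-1-benzofuran-3-yl (2Z)-2-methylbut-2-enoate, via mixed anhydride 21 (not isolated)
Conditions: 20, 2,4,6-Cl3C6H2COCl, Et3N, toluene, rt; then 19, 75 °C, no DMAP
Reagents that add atoms: none
Why: Yamaguchi esterification without nucleophilic catalyst; the secondary C3–OH attacks the unhindered angeloyl carbonyl of the mixed anhydride while the tertiary hydroxyl is too hindered to compete, and leaving out DMAP should avoid the addition–elimination pathway that turns angelates into tiglates.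

Step 16
Reactants: 22 (2S,3R)-5-acetyl-2-(2-hydroxypropan-2-yl)-6,7-dimethoxy-2,3-dihydro-1-benzofuran-3-yl (2Z)-2-methylbut-2-enoate
Product: 24 (2R,3R)-5-acetyl-6,7-dimethoxy-2-(prop-1-en-2-yl)-2,3-dihydro-1-benzofuran-3-yl (2Z)-2-methylbut-2-enoate (target), via sulfamate salt 23 (not isolated)
Conditions: Burgess reagent (MeO2C–N(−)–SO2–N(+)Et3), benzene, rt to 60 °C
Reagents that add atoms: none
Why: Burgess dehydration; the tertiary alcohol is sulfonylated and syn-elimination through a cyclic transition state should remove one of the six methyl hydrogens in preference to the single hindered C2–H, giving the isopropenyl group under neutral conditions that leave the Z-enoate, the benzylic ester and both stereocentres untouched (the C2 descriptor changes from S to R only through substituent priorities).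

**Compound list**

1 | gallacetophenone | CC(=O)c1ccc(O)c(O)c1O | starting material
2 | 1-[4-(benzyloxy)-2,3-dihydroxyphenyl]ethanone | CC(=O)c1ccc(OCc2ccccc2)c(O)c1O | intermediate
3 | 1-[4-(benzyloxy)-2,3-dimethoxyphenyl]ethanone | CC(=O)c1ccc(OCc2ccccc2)c(OC)c1OC | intermediate
4 | 2-[4-(benzyloxy)-2,3-dimethoxyphenyl]-2-methyl-1,3-dioxolane | CC1(OCCO1)c1ccc(OCc2ccccc2)c(OC)c1OC | intermediate
5 | 2,3-dimethoxy-4-(2-methyl-1,3-dioxolan-2-yl)phenol | CC1(OCCO1)c1ccc(O)c(OC)c1OC | intermediate
6 | 3-chloro-3-methylbut-1-yne | C#CC(C)(C)Cl | starting material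
7 | 2-{2,3-dimethoxy-4-[(2-methylbut-3-yn-2-yl)oxy]phenyl}-2-methyl-1,3-dioxolane | CC1(OCCO1)c1ccc(OC(C)(C)C#C)c(OC)c1OC | intermediate
8 | 2-{2,3-dimethoxy-4-[(2-methylbut-3-en-2-yl)oxy]phenyl}-2-methyl-1,3-dioxolane | CC1(OCCO1)c1ccc(OC(C)(C)C=C)c(OC)c1OC | intermediate
9 | ortho-dienone: 2,3-dimethoxy-4-(2-methyl-1,3-dioxolan-2-yl)-6-(3-methylbut-2-en-1-yl)cyclohexa-2,4-dien-1-one | O=C1C(CC=C(C)C)C=C(C2(C)OCCO2)C(OC)=C1OC | intermediate (not isolated)
10 | 2,3-dimethoxy-4-(2-methyl-1,3-dioxolan-2-yl)-6-(3-methylbut-2-en-1-yl)phenol | CC(C)=CCc1cc(C2(C)OCCO2)c(OC)c(OC)c1O | intermediate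
11 | tert-butyl[2,3-dimethoxy-4-(2-methyl-1,3-dioxolan-2-yl)-6-(3-methylbut-2-en-1-yl)phenoxy]dimethylsilane | CC(C)=CCc1cc(C2(C)OCCO2)c(OC)c(OC)c1O[Si](C)(C)C(C)(C)C | intermediate
12 | tert-butyl(6-{[(2R)-3,3-dimethyloxiran-2-yl]methyl}-2,3-dimethoxy-4-(2-methyl-1,3-dioxolan-2-yl)phenoxy)dimethylsilane | CC1(C)O[C@@H]1Cc1cc(C2(C)OCCO2)c(OC)c(OC)c1O[Si](C)(C)C(C)(C)C | intermediate
13 | epoxy phenol: 6-{[(2R)-3,3-dimethyloxiran-2-yl]methyl}-2,3-dimethoxy-4-(2-methyl-1,3-dioxolan-2-yl)phenol (reacts as its tetrabutylammonium phenoxide) | CC1(C)O[C@@H]1Cc1cc(C2(C)OCCO2)c(OC)c(OC)c1O | intermediate (not isolated)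
14 | 2-[(2S)-6,7-dimethoxy-5-(2-methyl-1,3-dioxolan-2-yl)-2,3-dihydro-1-benzofuran-2-yl]propan-2-ol | CC(C)(O)[C@H]1Oc2c(cc(C3(C)OCCO3)c(OC)c2OC)C1 | intermediate
15 | diethylsilane | CC[SiH2]CC | starting material
16 | diethyl({2-[(2S)-6,7-dimethoxy-5-(2-methyl-1,3-dioxolan-2-yl)-2,3-dihydro-1-benzofuran-2-yl]propan-2-yl}oxy)silane | CC[SiH](CC)OC(C)(C)[C@H]1Oc2c(cc(C3(C)OCCO3)c(OC)c2OC)C1 | intermediate
17 | cis-fused oxasilolane, (2R,3R) at C2/C3 of the dihydrobenzofuran, ring Si(Et2)–O–CMe2–C2–C3 | CC[Si]1(CC)OC(C)(C)[C@H]2Oc3c(cc(C4(C)OCCO4)c(OC)c3OC)[C@H]21 | intermediate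
18 | (2S,3R)-2-(2-hydroxypropan-2-yl)-6,7-dimethoxy-5-(2-methyl-1,3-dioxolan-2-yl)-2,3-dihydro-1-benzofuran-3-ol | CC(C)(O)[C@H]1Oc2c(cc(C3(C)OCCO3)c(OC)c2OC)[C@H]1O | intermediate
19 | 1-[(2S,3R)-3-hydroxy-2-(2-hydroxypropan-2-yl)-6,7-dimethoxy-2,3-dihydro-1-benzofuran-5-yl]ethanone | CC(C)(O)[C@H]1Oc2c(cc(C(C)=O)c(OC)c2OC)[C@H]1O | intermediate
20 | angelic acid | C/C=C(/C)C(=O)O | starting material
21 | mixed anhydride: (2Z)-2-methylbut-2-enoic 2,4,6-trichlorobenzoic anhydride | C/C=C(/C)C(=O)OC(=O)c1c(Cl)cc(Cl)cc1Cl | intermediate (not isolated)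
22 | (2S,3R)-5-acetyl-2-(2-hydroxypropan-2-yl)-6,7-dimethoxy-2,3-dihydro-1-benzofuran-3-yl (2Z)-2-methylbut-2-enoate | CC(C)(O)[C@H]1Oc2c(cc(C(C)=O)c(OC)c2OC)[C@H]1OC(=O)/C(C)=C\C | intermediate
23 | sulfamate salt: triethylammonium salt of the N-(methoxycarbonyl)sulfamate ester of the tertiary alcohol of 22 | COC(=O)[N-]S(=O)(=O)OC(C)(C)[C@H]1Oc2c(cc(C(C)=O)c(OC)c2OC)[C@H]1OC(=O)/C(C)=C\C.CC[NH+](CC)CC | intermediate (not isolated)
24 | (2R,3R)-5-acetyl-6,7-dimethoxy-2-(prop-1-en-2-yl)-2,3-dihydro-1-benzofuran-3-yl (2Z)-2-methylbut-2-enoate | C=C(C)[C@H]1Oc2c(cc(C(C)=O)c(OC)c2OC)[C@H]1OC(=O)/C(C)=C\C | target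

**Step count and risks**

Total step count: 16. Longest linear sequence: 16 steps (1 to 24); 6, 15 and 20 enter as purchased compounds.

Steps most likely to fail:

1. Step 12. Cleavage of the hindered benzylic C3–H may be slower than intermolecular redistribution or coupling of the Si–H, or than transfer dehydrogenation of the dihydrofuran ring to the benzofuran by the same catalyst and acceptor. The fallback replaces the silicon tether by a carbamate-directed radical 1,3-oxygenation (Hofmann–Löffler–Freytag-type hydrogen transfer), sets out from 14 and returns at 19. No silane is used, so the dioxolane is first removed (PPTS, THF–H2O) to give 1-[(2S)-2-(2-hydroxypropan-2-yl)-6,7-dimethoxy-2,3-dihydro-1-benzofuran-5-yl]ethanone F1, whose acetyl group also tempers the arene toward electrophilic bromine. CF3CH2NCO with CuCl (cat.) in DMF should give the N-(2,2,2-trifluoroethyl)carbamate F2, and acetyl hypobromite in CH2Cl2 at 0 °C in the dark the N-bromocarbamate F3. Irradiation with CBr4 in PhCF3 should let the nitrogen radical abstract the C3 hydrogen through a seven-membered transition state and give the C3 bromide F4 as an epimer mixture. Ag2CO3 in CH2Cl2 should make the carbamate carbonyl oxygen displace bromide on the face of the tether, giving the cis-fused six-membered iminocarbonate F5. Aqueous AcOH should hydrolyse it to the cyclic carbonate F6, and K2CO3 in MeOH should release the cis-diol 19, after which steps 15 and 16 follow unchanged.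

2. Step 16. Elimination may run toward C2–H and give the tetrasubstituted enol ether, or the tertiary sulfamate may ionise with participation of the neighbouring ester carbonyl and loss or migration of the angeloyl group. The fallback takes the ester out of the elimination by reversing the last two operations; it sets out from 19 and returns at 24. TESCl and imidazole in DMF at 0 °C should silylate only the secondary hydroxyl and give the 3-O-triethylsilyl ether F7. SOCl2 in pyridine at −20 to 0 °C should dehydrate the tertiary alcohol by E2 removal of an unhindered methyl hydrogen from the chlorosulfite, giving the isopropenyl silyl ether F8. Bu4NF buffered with AcOH in THF should give 1-[(2R,3R)-3-hydroxy-6,7-dimethoxy-2-(prop-1-en-2-yl)-2,3-dihydro-1-benzofuran-5-yl]ethanone F9. Angeloylation of F9 with the mixed anhydride 21 under the conditions of step 15 then gives 24.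

3. Step 15. Acylation of the C3–OH next to the cis quaternary carbon may be slow, which gives time for Z to E isomerisation of the angeloyl unit or for acyl transfer from the aroyl half of the mixed anhydride. The fallback builds the Z double bond after the ester is in place; it sets out from 19 and returns at 22. Esterification of 19 with 2-[bis(2,2,2-trifluoroethoxy)phosphoryl]propanoic acid (DCC, DMAP, CH2Cl2) should give the phosphonopropanoate F10. Still–Gennari olefination of F10 (KN(SiMe3)2, one equivalent, 18-crown-6, THF, −78 °C, then CH3CHO) should give the Z-configured 2-methylbut-2-enoate 22, which continues with step 16.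

Further compounds
F1 | step 12 | 1-[(2S)-2-(2-hydroxypropan-2-yl)-6,7-dimethoxy-2,3-dihydro-1-benzofuran-5-yl]ethanone | CC(C)(O)[C@H]1Oc2c(cc(C(C)=O)c(OC)c2OC)C1
F2 | step 12 | 2-[(2S)-5-acetyl-6,7-dimethoxy-2,3-dihydro-1-benzofuran-2-yl]propan-2-yl N-(2,2,2-trifluoroethyl)carbamate | FC(F)(F)CNC(=O)OC(C)(C)[C@H]1Oc2c(cc(C(C)=O)c(OC)c2OC)C1
F3 | step 12 | 2-[(2S)-5-acetyl-6,7-dimethoxy-2,3-dihydro-1-benzofuran-2-yl]propan-2-yl N-bromo-N-(2,2,2-trifluoroethyl)carbamate | FC(F)(F)CN(Br)C(=O)OC(C)(C)[C@H]1Oc2c(cc(C(C)=O)c(OC)c2OC)C1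
F4 | step 12 | 2-[(2R)-5-acetyl-3-bromo-6,7-dimethoxy-2,3-dihydro-1-benzofuran-2-yl]propan-2-yl N-(2,2,2-trifluoroethyl)carbamate (C3 epimers) | FC(F)(F)CNC(=O)OC(C)(C)[C@H]1Oc2c(cc(C(C)=O)c(OC)c2OC)C1Br
F5 | step 12 | cis-fused cyclic iminocarbonate (six-membered ring O–C(=NCH2CF3)–O bridging the CMe2 oxygen and C3, 5-acetyl-6,7-dimethoxy) | FC(F)(F)CN=C1OC(C)(C)[C@H]2Oc3c(cc(C(C)=O)c(OC)c3OC)[C@H]2O1
F6 | step 12 | cis-fused cyclic carbonate of diol 19 | O=C1OC(C)(C)[C@H]2Oc3c(cc(C(C)=O)c(OC)c3OC)[C@H]2O1
F7 | step 16 | 1-[(2S,3R)-2-(2-hydroxypropan-2-yl)-6,7-dimethoxy-3-(triethylsilyloxy)-2,3-dihydro-1-benzofuran-5-yl]ethanone | CC(C)(O)[C@H]1Oc2c(cc(C(C)=O)c(OC)c2OC)[C@H]1O[Si](CC)(CC)CC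
F8 | step 16 | 1-[(2R,3R)-6,7-dimethoxy-2-(prop-1-en-2-yl)-3-(triethylsilyloxy)-2,3-dihydro-1-benzofuran-5-yl]ethanone | C=C(C)[C@H]1Oc2c(cc(C(C)=O)c(OC)c2OC)[C@H]1O[Si](CC)(CC)CC
F9 | step 16 | 1-[(2R,3R)-3-hydroxy-6,7-dimethoxy-2-(prop-1-en-2-yl)-2,3-dihydro-1-benzofuran-5-yl]ethanone | C=C(C)[C@H]1Oc2c(cc(C(C)=O)c(OC)c2OC)[C@H]1O
F10 | step 15 | (2S,3R)-5-acetyl-2-(2-hydroxypropan-2-yl)-6,7-dimethoxy-2,3-dihydro-1-benzofuran-3-yl 2-[bis(2,2,2-trifluoroethoxy)phosphoryl]propanoate | CC(C)(O)[C@H]1Oc2c(cc(C(C)=O)c(OC)c2OC)[C@H]1OC(=O)C(C)P(=O)(OCC(F)(F)F)OCC(F)(F)F
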